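**Retrosynthetic overview**

1. Target 17 ⇐ removal of two aryl MOM groups and a late E-selective allylic hydroxylation of chromene 14 at its isopropylidene terminus.
2. 14 ⇐ one-pot disconnection of C4–C4a and, as the ring closure, O1–C8a: (S)-oxaborole 6 (C2 stereocentre, cis C3=C4 locked in a temporary five-membered B–O ring) plus aryl bromide chloride 12 (Br at the future C4a, Cl at the future C8a).
3. 6 ⇐ (S)-dehydrolinalool 4 ⇐ (2S,3S)-epoxygeraniol 2 ⇐ geraniol 1; the quaternary epoxide carbon becomes C2 of the chromene and its C–O bond is never broken.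
4. 12 ⇐ B-alkyl Suzuki–Miyaura coupling at iodine of 2-bromo-1-chloro-4-iodobenzene 10 with the 9-BBN adduct of bis-MOM 3-vinylcatechol 9 (from 2,3-dihydroxybenzaldehyde 7).
5. Enabling feature and ring order: O1 sits on the fully substituted C2 (no hydrogen on the carbinol carbon, so an aryl–Pd–alkoxide can only reductively eliminate), and the cis C3=C4 bond holds O1 over C8a of the central benzene ring, whose C4a/C8a/C6 pattern maps onto Br/Cl/I of 10. Both benzene rings are bought; the pyran ring is the only ring made and is closed last.

Key step: step 8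

Remark: chromene numbering O1, C2, C3, C4, C4a, C5 to C8, C8a is used; the single stereocentre C2 is S; 2-bromo-1-chloro-4-iodobenzene is taken as a purchasable building block.

**Route**

Step 1
Reactants: 1 geraniol
Product: 2 (2S,3S)-2,3-epoxygeraniol
Conditions: Ti(OiPr)4 (5 mol %), L-(+)-diethyl tartrate (6 mol %), t-BuOOH (2 equiv, anhydrous), 4 Å MS, CH2Cl2, −20 °C
Reagents that add atoms: tert-butyl hydroperoxide, CC(C)(C)OO
Why: Sharpless asymmetric epoxidation, in which the tetravalent titanium–tartrate complex binds the allylic hydroxyl and should deliver oxygen to one face of the 2,3-alkene only, so that L-(+)-tartrate with the E-allylic alcohol sets the (2S,3S) epoxide while the remote 6,7-alkene, which has no directing hydroxyl, stays untouched.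

Step 2
Reactants: 2 (2S,3S)-2,3-epoxygeraniol
Product: 3 (2S,3R)-3-(chloromethyl)-2-methyl-2-(4-methylpent-3-en-1-yl)oxirane
Conditions: PPh3, NaHCO3, CCl4, reflux
Reagents that add atoms: tetrachloromethane, ClC(Cl)(Cl)Cl
Why: Appel reaction, which converts the primary alcohol into the chloride under neutral buffered conditions that should leave the trisubstituted epoxide and both stereocentres unchanged (the descriptor at the CH carbon changes only because CH2Cl outranks the ring carbon).

Step 3
Reactants: 3 (2S,3R)-3-(chloromethyl)-2-methyl-2-(4-methylpent-3-en-1-yl)oxirane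
Product: 4 (3S)-3,7-dimethyloct-6-en-1-yn-3-ol
Conditions: n-BuLi (3.2 equiv), THF, −40 °C to −20 °C; then H2O
Reagents that add atoms: none
Why: Base-induced double elimination of a 2,3-epoxy chloride (lithiation next to chlorine opens the epoxide, a second elimination expels chloride and gives the alkyne), in which the C–O bond at the quaternary carbon is never broken, so the epoxide stereocentre should be carried unchanged into the tertiary propargylic alcohol.

Step 4
Reactants: 4 (3S)-3,7-dimethyloct-6-en-1-yn-3-ol
Product: 6 (5S)-5-methyl-5-(4-methylpent-3-en-1-yl)-1,2-oxaborol-2(5H)-ol, via Z-alkenyl pinacol boronate 5 (not isolated)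
Conditions: [RhCl(cod)]2 (1.5 mol %), P(iPr)3 (6 mol %), Et3N, pinacolborane (1.0 equiv; 4 in 1.2 equiv), cyclohexane, rt; then aq. NH4Cl/THF, rt
Reagents that add atoms: pinacolborane, [H]B1OC(C)(C)C(C)(C)O1; water, O
Why: Rhodium-catalysed formal trans-hydroboration of a terminal alkyne through a rhodium vinylidene should place boron on the terminal carbon cis to the carbinol substituent, and on aqueous work-up the tertiary oxygen displaces pinacol from the cis boron to give the five-membered cyclic hemiester, which freezes the Z geometry and leaves the stereocentre untouched.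

Step 5
Reactants: 7 2,3-dihydroxybenzaldehyde
Product: 8 2,3-bis(methoxymethoxy)benzaldehyde
Conditions: MOMCl (3 equiv), iPr2NEt (4 equiv), CH2Cl2, 0 °C to rt
Reagents that add atoms: chloromethyl methyl ether, COCCl
Why: O-alkylation of both phenols with a chloromethyl ether and a hindered amine base, chosen because MOM ethers should survive ylides, boranes and hot phosphate base and can be removed last without Brønsted acid.

Step 6
Reactants: 8 2,3-bis(methoxymethoxy)benzaldehyde
Product: 9 1,2-bis(methoxymethoxy)-3-vinylbenzene
Conditions: Ph3PCH3Br, KOtBu, THF, 0 °C to rt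
Reagents that add atoms: methyltriphenylphosphonium bromide, C[P+](c1ccccc1)(c1ccccc1)c1ccccc1.[Br-]
Why: Wittig methylenation of an aryl aldehyde with the non-stabilised ylide, with no stereochemistry involved.

Step 7
Reactants: 9 1,2-bis(methoxymethoxy)-3-vinylbenzene; 10 2-bromo-1-chloro-4-iodobenzene
Product: 12 1-[2-(3-bromo-4-chlorophenyl)ethyl]-2,3-bis(methoxymethoxy)benzene, via B-alkyl-9-BBN adduct 11 (not isolated)
Conditions: 9-BBN (1.05 equiv), THF, 0 °C to rt; then 10 (1.1 equiv), PdCl2(dppf) (3 mol %), aq. K3PO4, DMF, rt
Reagents that add atoms: none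
Why: Anti-Markovnikov hydroboration of the styrene with 9-BBN followed by B-alkyl Suzuki–Miyaura coupling, which at room temperature should take place only at the C–I bond (oxidative addition I before Br before Cl) and so leaves Br and Cl in place for step 8.

Step 8
Reactants: 6 (5S)-5-methyl-5-(4-methylpent-3-en-1-yl)-1,2-oxaborol-2(5H)-ol; 12 1-[2-(3-bromo-4-chlorophenyl)ethyl]-2,3-bis(methoxymethoxy)benzene
Product: 14 (2S)-6-[2-[2,3-bis(methoxymethoxy)phenyl]ethyl]-2-methyl-2-(4-methylpent-3-en-1-yl)-2H-chromene, via Z-configured chloro alcohol 13 (not isolated)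
Conditions: 6 (1.05 equiv), Pd(OAc)2 (5 mol %), 2-(di-tert-butylphosphino)-1,1′-binaphthyl (7.5 mol %), K3PO4 (3 equiv), H2O (3 equiv), toluene, 60 °C then 95 °C, argon, dark
Reagents that add atoms: none
Why: Proposed new method: one palladium/di-tert-butyl(biaryl)phosphine catalyst is asked to run two cycles in a row, (a) oxidative addition of zerovalent palladium into the C–Br bond of 12, transmetalation of the alkenyl–B bond of 6 (activated as its hydroxy/phosphate borate) and C–C reductive elimination to give chloro alcohol 13, then (b) oxidative addition into the neighbouring C8a–Cl bond, exchange of chloride for the tertiary alkoxide O1 on divalent palladium and C–O reductive elimination. The closest known reaction types are the Suzuki–Miyaura coupling of cyclic alkenylboronic hemiesters with aryl halides and the palladium-catalysed intramolecular etherification of tertiary alcohols with aryl bromides and chlorides (Buchwald–Hartwig C–O coupling), which are only merged here. The pyran ring is the only ring closed, and it closes as a six-membered ring by C(sp2)–O reductive elimination from a seven-membered oxapalladacycle (Pd, C8a, C4a, C4, C3, C2, O1), forming O1–C8a. No new stereocentre is formed: C2 comes from 6 with all four of its bonds intact, and the cis C3=C4 geometry is the one frozen in the oxaborole ring and should be transferred with retention. The step needs Br-before-Cl chemoselectivity (secured by the halide reactivity order and the 60 °C first stage, which puts C4 on the former C–Br carbon and so gives the 6-substituted and not the 7-substituted chromene), and it needs C–O reductive elimination to beat β-hydride elimination, which is impossible here because O1 sits on the fully substituted C2. A second intermolecular Suzuki coupling at C–Cl is held back by using 6 in only slight excess, and light is excluded because 2H-chromenes ring-open photochemically, which would scramble C2.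

Step 9
Reactants: 14 (2S)-6-[2-[2,3-bis(methoxymethoxy)phenyl]ethyl]-2-methyl-2-(4-methylpent-3-en-1-yl)-2H-chromene
Product: 15 (2E)-5-[(2S)-6-[2-[2,3-bis(methoxymethoxy)phenyl]ethyl]-2-methyl-2H-chromen-2-yl]-2-methylpent-2-en-1-ol
Conditions: SeO2 (20 mol %), t-BuOOH (3 equiv), salicylic acid (10 mol %), CH2Cl2, 0 °C to rt, dark
Reagents that add atoms: tert-butyl hydroperoxide, CC(C)(C)OO (terminal oxidant; the oxygen is relayed through the catalyst SeO2, O=[Se]=O)
Why: SeO2-catalysed allylic hydroxylation (ene reaction then [2,3]-sigmatropic shift) is selective for the E-methyl group of a trisubstituted isopropylidene alkene and should give the E-allylic alcohol, while the chromene C3=C4 bond has no allylic hydrogen (C2 is quaternary) and should not react.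

Step 10
Reactants: 15 (2E)-5-[(2S)-6-[2-[2,3-bis(methoxymethoxy)phenyl]ethyl]-2-methyl-2H-chromen-2-yl]-2-methylpent-2-en-1-ol
Product: 17 3-[2-[(2S)-2-[(3E)-5-hydroxy-4-methylpent-3-en-1-yl]-2-methyl-2H-chromen-6-yl]ethyl]benzene-1,2-diol, via tris(trimethylsilyl) ether 16 (not isolated)
Conditions: Me3SiOTf (6 equiv), 2,2′-bipyridyl (9 equiv), MeCN, 0 °C to rt; then H2O, rt; argon, dark
Reagents that add atoms: none
Why: The Me3SiOTf/2,2′-bipyridyl pair converts aryl MOM ethers into aryl silyl ethers (the MOM carbon leaves as an N-(methoxymethyl)bipyridinium salt) without free Brønsted acid and silylates the allylic hydroxyl in passing, and water then hydrolyses all O–SiMe3 bonds, so the acid-sensitive tertiary allylic aryl ether at C2 and the allylic alcohol should survive.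

**Compound list**

1 | geraniol, (2E)-3,7-dimethylocta-2,6-dien-1-ol | CC(C)=CCC/C(C)=C/CO | starting material
2 | (2S,3S)-2,3-epoxygeraniol, [(2S,3S)-3-methyl-3-(4-methylpent-3-en-1-yl)oxiran-2-yl]methanol | CC(C)=CCC[C@]1(C)O[C@H]1CO | intermediate
3 | (2S,3R)-3-(chloromethyl)-2-methyl-2-(4-methylpent-3-en-1-yl)oxirane (chloride of 2, same spatial arrangement) | CC(C)=CCC[C@]1(C)O[C@H]1CCl | intermediate
4 | (S)-dehydrolinalool, (3S)-3,7-dimethyloct-6-en-1-yn-3-ol | CC(C)=CCC[C@](C)(O)C#C | intermediate
5 | (1Z,3S)-3,7-dimethyl-1-(4,4,5,5-tetramethyl-1,3,2-dioxaborolan-2-yl)octa-1,6-dien-3-ol | CC(C)=CCC[C@](C)(O)/C=C\B1OC(C)(C)C(C)(C)O1 | intermediate (not isolated)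
6 | (5S)-5-methyl-5-(4-methylpent-3-en-1-yl)-1,2-oxaborol-2(5H)-ol | CC(C)=CCC[C@@]1(C)C=CB(O)O1 | intermediate
7 | 2,3-dihydroxybenzaldehyde | O=Cc1cccc(O)c1O | starting material
8 | 2,3-bis(methoxymethoxy)benzaldehyde | O=Cc1cccc(OCOC)c1OCOC | intermediate
9 | 1,2-bis(methoxymethoxy)-3-vinylbenzene | C=Cc1cccc(OCOC)c1OCOC | intermediate
10 | 2-bromo-1-chloro-4-iodobenzene | Clc1ccc(I)cc1Br | starting material
11 | 9-[2-[2,3-bis(methoxymethoxy)phenyl]ethyl]-9-borabicyclo[3.3.1]nonane | COCOc1cccc(CCB2C3CCCC2CCC3)c1OCOC | intermediate (not isolated)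
12 | 1-[2-(3-bromo-4-chlorophenyl)ethyl]-2,3-bis(methoxymethoxy)benzene | COCOc1cccc(CCc2ccc(Cl)c(Br)c2)c1OCOC | intermediate
13 | (1Z,3S)-1-[2-chloro-5-[2-[2,3-bis(methoxymethoxy)phenyl]ethyl]phenyl]-3,7-dimethylocta-1,6-dien-3-ol | CC(C)=CCC[C@](C)(O)/C=C\c1cc(CCc2cccc(OCOC)c2OCOC)ccc1Cl | intermediate (not isolated)
14 | (2S)-6-[2-[2,3-bis(methoxymethoxy)phenyl]ethyl]-2-methyl-2-(4-methylpent-3-en-1-yl)-2H-chromene | CC(C)=CCC[C@@]1(C)C=Cc2cc(CCc3cccc(OCOC)c3OCOC)ccc2O1 | intermediate
15 | (2E)-5-[(2S)-6-[2-[2,3-bis(methoxymethoxy)phenyl]ethyl]-2-methyl-2H-chromen-2-yl]-2-methylpent-2-en-1-ol | C/C(=C\CC[C@@]1(C)C=Cc2cc(CCc3cccc(OCOC)c3OCOC)ccc2O1)CO | intermediate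
16 | tris(trimethylsilyl) ether of 17 (both catechol oxygens and the allylic oxygen silylated) | C/C(=C\CC[C@@]1(C)C=Cc2cc(CCc3cccc(O[Si](C)(C)C)c3O[Si](C)(C)C)ccc2O1)CO[Si](C)(C)C | intermediate (not isolated)
17 | 3-[2-[(2S)-2-[(3E)-5-hydroxy-4-methylpent-3-en-1-yl]-2-methyl-2H-chromen-6-yl]ethyl]benzene-1,2-diol (CNP0267525.1) | C/C(=C\CC[C@@]1(C)C=Cc2cc(CCc3cccc(O)c3O)ccc2O1)CO | target

**Step count and risks**

Total steps: 10. Longest linear sequence: 7 steps (steps 1, 2, 3, 4, 8, 9, 10).

Steps most likely to fail:

1. Step 8 (the labelled step). The second catalytic cycle may stall because oxidative addition into the hindered C8a–Cl bond or C–O reductive elimination is slow. The Z geometry may erode during transmetalation. Zerovalent palladium may also ionise the allylic C2–O bond of the product and erode the stereocentre. The fallback uses known chemistry only and sets out from alkynol 4 and aryl halide 12. Sonogashira coupling (PdCl2(PPh3)2, CuI, Et3N, 60 °C) at the C–Br bond should give the chloroaryl alkynol F1. Semi-hydrogenation over Pd/CaCO3 poisoned with Pb(OAc)2 and quinoline (Lindlar conditions, H2, EtOAc) should give the Z-alkene 13, now isolated. A separate palladium-catalysed intramolecular etherification of the tertiary alcohol (Pd(OAc)2, 2-(di-tert-butylphosphino)-1,1′-binaphthyl, Cs2CO3, toluene, 80 °C) then closes O1–C8a, and the fallback comes back to the route at 14.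

2. Step 4. The Z selectivity may erode by rhodium hydride isomerisation once the alkyne is consumed, and the free tertiary carbinol may be lost by dehydration at the vinylidene stage. The fallback sets out from 4. Double deprotonation (n-BuLi, 2.1 equiv, THF, −78 °C), borylation with 2-isopropoxy-4,4,5,5-tetramethyl-1,3,2-dioxaborolane and quenching with HCl in Et2O should give the alkynyl pinacol boronate F2. Hydrozirconation with Cp2Zr(H)Cl (2.2 equiv, THF) and protonolysis of the C–Zr bond with water should give, by syn addition, the Z-alkenyl boronate 5. This closes to the oxaborole on work-up, and the fallback comes back at 6.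

3. Step 9. Conversion may stop early, the alcohol may be over-oxidised to the enal, and competing oxidation at the benzylic CH2 groups may set in. The fallback sets out from 14. Cross-metathesis with methacrolein (second-generation Hoveyda–Grubbs catalyst, CH2Cl2, 40 °C) should exchange the terminal isopropylidene for the E-configured 2-methyl enal F3. Luche reduction (NaBH4, CeCl3·7H2O, MeOH, 0 °C) should then give the allylic alcohol, and the fallback comes back at 15.

**Further compounds**

F1 | step 8 | (3S)-1-[2-chloro-5-[2-[2,3-bis(methoxymethoxy)phenyl]ethyl]phenyl]-3,7-dimethyloct-6-en-1-yn-3-ol | CC(C)=CCC[C@](C)(O)C#Cc1cc(CCc2cccc(OCOC)c2OCOC)ccc1Cl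
F2 | step 4 | (3S)-3,7-dimethyl-1-(4,4,5,5-tetramethyl-1,3,2-dioxaborolan-2-yl)oct-6-en-1-yn-3-ol | CC(C)=CCC[C@](C)(O)C#CB1OC(C)(C)C(C)(C)O1
F3 | step 9 | (2E)-5-[(2S)-6-[2-[2,3-bis(methoxymethoxy)phenyl]ethyl]-2-methyl-2H-chromen-2-yl]-2-methylpent-2-enal | C/C(=C\CC[C@@]1(C)C=Cc2cc(CCc3cccc(OCOC)c3OCOC)ccc2O1)C=O
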